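**Retrosynthetic overview**
1. Target 18 ⇒ Julia–Kocienski olefination (side-chain C9=C10) of dioxolane enal 13 with (Z)-hexenyl sulfone 16; 13 ⇒ cross-metathesis of terminal alkene 11 with but-2-enal.
2. 11 ⇒ C3–CH2CO2Me bond by catalyst-controlled addition of a silyl ketene acetal to the peroxycarbenium ion from ketal 9 (sets C3, resolves C5).
3. 9 ⇒ dioxolanol 8 ⇒ aerobic ring expansion of cyclopropanol 6 (three-membered carbocycle to five-membered 1,2-dioxolane); the only ring of the target is formed here.
4. 6 ⇒ cyclopropanation of silyl enol ether 4 ⇒ conjugate addition of hept-6-enyl Grignard reagent to 3-methylbut-3-en-2-one.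

Assumption: tert-butyl[(1-methoxyethenyl)oxy]dimethylsilane (the silyl enol form of methyl acetate) and 1-phenyl-1H-tetrazole-5-thiol are bought and used as reagents.
Assumption: which enantiomer of the step 5 catalyst gives 3R must be found by experiment; the route is written with the one that does (both are equally accessible).

**Step 1**
Reactants: 1 7-bromohept-1-ene; 2 3-methylbut-3-en-2-one
Product: 4 trimethyl[(3-methylundeca-2,10-dien-2-yl)oxy]silane (E/Z mixture), via hept-6-en-1-ylmagnesium bromide 3 (not isolated)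
Conditions: Mg, THF, rt; then 2, CuBr·SMe2 (5 mol %), TMSCl (2 equiv), THF, −78 °C; Et3N, pentane work-up
Reagents that add atoms: chlorotrimethylsilane, C[Si](C)(C)Cl; magnesium, [Mg] (stays in 3 only)
Why: Copper-catalysed conjugate addition of the Grignard reagent to the unhindered methylene terminus of the enone, with TMSCl trapping the regiodefined tetrasubstituted enolate on oxygen; no stereocentre is formed and the enol ether geometry is of no consequence.

**Step 2**
Reactants: 4 trimethyl[(3-methylundeca-2,10-dien-2-yl)oxy]silane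
Product: 6 1,2-dimethyl-2-(oct-7-en-1-yl)cyclopropan-1-ol (racemic, both diastereomers), via [1,2-dimethyl-2-(oct-7-en-1-yl)cyclopropoxy]trimethylsilane 5 (not isolated)
Conditions: Et2Zn, CH2I2 (1.3 equiv each), CH2Cl2, 0 °C; then K2CO3 (cat.), MeOH, 0 °C
Reagents that add atoms: diiodomethane, ICI
Why: Furukawa-type Simmons–Smith cyclopropanation, in which the electrophilic zinc carbenoid should react much faster with the electron-rich silyl enol ether than with the monosubstituted terminal alkene, followed by methanolysis of the labile tertiary trimethylsilyl ether; both new stereocentres are racemic and are erased or reset later.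

**Step 3**
Reactants: 6 1,2-dimethyl-2-(oct-7-en-1-yl)cyclopropan-1-ol
Product: 8 3,5-dimethyl-5-(oct-7-en-1-yl)-1,2-dioxolan-3-ol (racemic, both diastereomers), via 4-hydroperoxy-4-methyldodec-11-en-2-one 7 (not isolated)
Conditions: Mn(acac)3 (2 mol %), O2 (1 atm), benzene, rt
Reagents that add atoms: dioxygen, O=O
Why: Manganese-catalysed aerobic oxidative ring expansion of a cyclopropanol (radical chain): the alkoxy radical undergoes β-scission of the more substituted C1–C2 bond to the tertiary β-keto radical, O2 capture and hydrogen transfer give hydroperoxy ketone 7, and this closes to the five-membered peroxyhemiketal; C5 is formed as a racemate and C3 is a labile hemiketal centre.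

**Step 4**
Reactants: 8 3,5-dimethyl-5-(oct-7-en-1-yl)-1,2-dioxolan-3-ol
Product: 9 3-methoxy-3,5-dimethyl-5-(oct-7-en-1-yl)-1,2-dioxolane (racemic at C5, both C3 epimers)
Conditions: MeOH, pyridinium p-toluenesulfonate (cat.), 4 Å MS, rt
Reagents that add atoms: methanol, CO
Why: Acid-catalysed ketalisation of the peroxyhemiketal, established for 1,2-dioxolan-3-ols; the di-tertiary peroxide is stable to the weak acid and the C3 mixture is erased in step 5.

**Step 5**
Reactants: 9 3-methoxy-3,5-dimethyl-5-(oct-7-en-1-yl)-1,2-dioxolane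
Product: 11 methyl 2-[(3R,5S)-3,5-dimethyl-5-(oct-7-en-1-yl)-1,2-dioxolan-3-yl]acetate, via 3,5-dimethyl-5-(oct-7-en-1-yl)-1,2-dioxolan-3-ylium ion 10 (not isolated)
Conditions: tert-butyl[(1-methoxyethenyl)oxy]dimethylsilane (0.6 equiv), chiral imidodiphosphorimidate acid (IDPi; BINOL-derived, 3,3'-diaryl, N-triflyl; 3 mol %), toluene, 4 Å MS, −78 °C; chromatography
Reagents that add atoms: tert-butyl[(1-methoxyethenyl)oxy]dimethylsilane, C=C(OC)O[Si](C)(C)C(C)(C)C
Why: Proposed new method: catalytic enantioselective Mukaiyama-type substitution at a peroxycarbenium ion. The ketene acetal silylates the IDPi acid to a silylium/IDPi ion pair, which abstracts methoxide from either C3 epimer of 9 to give the planar 1,2-dioxolan-3-ylium ion 10 inside the confined chiral anion; the ketene acetal then adds to the face that gives 3R and silyl transfer regenerates the catalyst. The closest known reactions are the achiral TiCl4- or SnCl4-mediated additions of silyl ketene acetals to 3-alkoxy-1,2-dioxolanes and the IDPi-catalysed enantioselective additions of silyl ketene acetals to cyclic aliphatic oxocarbenium ions. C5 is not touched, so with 0.6 equiv of nucleophile the (5S)-enantiomer of 9 reacts faster, because its catalyst-preferred face is also the face anti to the long C5 chain (matched kinetic resolution); 11 (acetate arm trans to the chain) is separated from unreacted (5R)-9 and the minor cis isomer, with a maximum yield of 50% from racemic 9.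

**Step 6**
Reactants: 11 methyl 2-[(3R,5S)-3,5-dimethyl-5-(oct-7-en-1-yl)-1,2-dioxolan-3-yl]acetate; 12 (E)-but-2-enal
Product: 13 methyl 2-[(3R,5S)-3,5-dimethyl-5-[(7E)-9-oxonon-7-en-1-yl]-1,2-dioxolan-3-yl]acetate
Conditions: 12 (5 equiv), second-generation Hoveyda–Grubbs catalyst RuCl2(H2IMes)(=CH-2-iPrO-C6H4) (5 mol %), CH2Cl2, 40 °C
Reagents that add atoms: none
Why: Olefin cross-metathesis of a terminal alkene with an excess of an electron-poor enal gives the E-enal under thermodynamic control, and dialkyl peroxides and esters are inert to the ruthenium carbene; no stereocentre is affected.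

**Step 7**
Reactants: 14 (3Z)-hex-3-en-1-ol
Product: 15 5-{[(3Z)-hex-3-en-1-yl]sulfanyl}-1-phenyl-1H-tetrazole
Conditions: 1-phenyl-1H-tetrazole-5-thiol, PPh3, diisopropyl azodicarboxylate, THF, 0 °C → rt
Reagents that add atoms: 1-phenyl-1H-tetrazole-5-thiol, Sc1nnnn1-c1ccccc1
Why: Mitsunobu thioetherification of a primary alcohol; the Z-alkene is not involved.

**Step 8**
Reactants: 15 5-{[(3Z)-hex-3-en-1-yl]sulfanyl}-1-phenyl-1H-tetrazole
Product: 16 5-{[(3Z)-hex-3-en-1-yl]sulfonyl}-1-phenyl-1H-tetrazole
Conditions: (NH4)6Mo7O24·4H2O (10 mol %), 30% H2O2, EtOH, 0 °C → rt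
Reagents that add atoms: hydrogen peroxide, OO
Why: Molybdate-catalysed sulfide-to-sulfone oxidation, which is chemoselective for sulfur over an isolated Z-alkene.

**Step 9**
Reactants: 13 methyl 2-[(3R,5S)-3,5-dimethyl-5-[(7E)-9-oxonon-7-en-1-yl]-1,2-dioxolan-3-yl]acetate; 16 5-{[(3Z)-hex-3-en-1-yl]sulfonyl}-1-phenyl-1H-tetrazole
Product: 18 methyl 2-[(3R,5S)-3,5-dimethyl-5-[(7E,9E,12Z)-pentadeca-7,9,12-trien-1-yl]-1,2-dioxolan-3-yl]acetate, via potassium (3Z)-1-[(1-phenyl-1H-tetrazol-5-yl)sulfonyl]hex-3-en-1-ide 17 (not isolated)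
Conditions: 16 (1.2 equiv), KN(SiMe3)2 (1.15 equiv), DME, −60 °C, 30 min; then 13, −60 °C → rt
Reagents that add atoms: potassium bis(trimethylsilyl)amide, C[Si](C)(C)[N-][Si](C)(C)C.[K+] (potassium stays in 17 only)
Why: Julia–Kocienski olefination: the pre-formed sulfonyl carbanion adds to the enal, and Smiles rearrangement with loss of SO2 and tetrazolone gives the new C9=C10 alkene with E selectivity (phenyltetrazolyl sulfone, potassium counter-ion, DME). No free base remains to enolise the ester or open the dioxolane, and the 7E and 12Z alkenes and both ring stereocentres are untouched.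

**Compound list**
1 | 7-bromohept-1-ene | C=CCCCCCBr | starting material
2 | 3-methylbut-3-en-2-one | CC(=O)C(C)=C | starting material
3 | hept-6-en-1-ylmagnesium bromide | C=CCCCCC[Mg]Br | intermediate (not isolated)
4 | trimethyl[(3-methylundeca-2,10-dien-2-yl)oxy]silane, E/Z mixture | C=CCCCCCCC(C)=C(C)O[Si](C)(C)C | intermediate
5 | [1,2-dimethyl-2-(oct-7-en-1-yl)cyclopropoxy]trimethylsilane, racemic, both diastereomers | C=CCCCCCCC1(C)CC1(C)O[Si](C)(C)C | intermediate (not isolated)
6 | 1,2-dimethyl-2-(oct-7-en-1-yl)cyclopropan-1-ol, racemic, both diastereomers | C=CCCCCCCC1(C)CC1(C)O | intermediate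
7 | 4-hydroperoxy-4-methyldodec-11-en-2-one, racemic | CC(=O)CC(C)(OO)CCCCCCC=C | intermediate (not isolated)
8 | 3,5-dimethyl-5-(oct-7-en-1-yl)-1,2-dioxolan-3-ol, racemic, both diastereomers | C=CCCCCCCC1(C)CC(C)(O)OO1 | intermediate
9 | 3-methoxy-3,5-dimethyl-5-(oct-7-en-1-yl)-1,2-dioxolane, racemic, both diastereomers | C=CCCCCCCC1(C)CC(C)(OC)OO1 | intermediate
10 | 3,5-dimethyl-5-(oct-7-en-1-yl)-1,2-dioxolan-3-ylium ion (ion pair with the chiral anion) | C=CCCCCCCC1(C)CC(C)=[O+]O1 | intermediate (not isolated)
11 | methyl 2-[(3R,5S)-3,5-dimethyl-5-(oct-7-en-1-yl)-1,2-dioxolan-3-yl]acetate | C=CCCCCCC[C@@]1(C)C[C@](C)(CC(=O)OC)OO1 | intermediate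
12 | (E)-but-2-enal | C/C=C/C=O | starting material
13 | methyl 2-[(3R,5S)-3,5-dimethyl-5-[(7E)-9-oxonon-7-en-1-yl]-1,2-dioxolan-3-yl]acetate | O=C/C=C/CCCCCC[C@@]1(C)C[C@](C)(CC(=O)OC)OO1 | intermediate
14 | (3Z)-hex-3-en-1-ol | CC/C=C\CCO | starting material
15 | 5-{[(3Z)-hex-3-en-1-yl]sulfanyl}-1-phenyl-1H-tetrazole | CC/C=C\CCSc1nnnn1-c1ccccc1 | intermediate
16 | 5-{[(3Z)-hex-3-en-1-yl]sulfonyl}-1-phenyl-1H-tetrazole | CC/C=C\CCS(=O)(=O)c1nnnn1-c1ccccc1 | intermediate
17 | potassium (3Z)-1-[(1-phenyl-1H-tetrazol-5-yl)sulfonyl]hex-3-en-1-ide | CC/C=C\C[CH-]S(=O)(=O)c1nnnn1-c1ccccc1.[K+] | intermediate (not isolated)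
18 | methyl 2-[(3R,5S)-3,5-dimethyl-5-[(7E,9E,12Z)-pentadeca-7,9,12-trien-1-yl]-1,2-dioxolan-3-yl]acetate | CC/C=C\C/C=C/C=C/CCCCCC[C@@]1(C)C[C@](C)(CC(=O)OC)OO1 | target

**Step count**
Total: 9 steps. Longest linear sequence: 7 steps (steps 1–6 and 9).

**Steps most likely to fail**

Step 5 (the proposed new reaction; the catalyst may not override the small Me/alkyl bias at C5, or the silylium catalyst may degrade the peroxide). The fallback sets out from 9 and comes back at 11. Ketal 9 is treated with the same silyl ketene acetal and stoichiometric TiCl4 in CH2Cl2 at −78 °C, the established achiral Lewis-acid alkylation of 3-alkoxy-1,2-dioxolanes. This gives racemic methyl 2-[(3R*,5S*)-3,5-dimethyl-5-(oct-7-en-1-yl)-1,2-dioxolan-3-yl]acetate F3 together with its cis isomer. F3 is separated from the cis isomer on silica and resolved by preparative HPLC on a chiral stationary phase to give 11.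

Step 2 (the hindered tetrasubstituted enol ether may react slowly, so that the carbenoid also attacks the terminal alkene). The fallback sets out from 4 and comes back at 6 without any carbenoid. Hydroxymethylation of 4 with aqueous formaldehyde and Yb(OTf)3 in THF gives 3-(hydroxymethyl)-3-methylundec-10-en-2-one F1. Iodination with I2, PPh3 and imidazole gives 3-(iodomethyl)-3-methylundec-10-en-2-one F2. SmI2 in THF at −78 °C then closes the three-membered ring by an intramolecular Barbier-type 1,3-cyclisation onto the ketone to give 6.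

Step 9 (incomplete E selectivity at C9=C10, or base-induced damage to the β-peroxy ester). The fallback sets out from 11 and 14 and comes back at 18, replacing the olefination by an sp2–sp2 coupling. Cross-metathesis of 11 with 2-ethenyl-4,4,5,5-tetramethyl-1,3,2-dioxaborolane, using the second-generation Grubbs catalyst RuCl2(=CHPh)(H2IMes)(PCy3) in CH2Cl2 at 40 °C, gives methyl 2-[(3R,5S)-3,5-dimethyl-5-[(7E)-8-(4,4,5,5-tetramethyl-1,3,2-dioxaborolan-2-yl)oct-7-en-1-yl]-1,2-dioxolan-3-yl]acetate F4. Separately, 14 is oxidised with Dess–Martin periodinane to (3Z)-hex-3-enal F5, and Takai iodo-olefination (CrCl2, CHI3, THF, 0 °C; no peroxide is present here) gives (1E,4Z)-1-iodohepta-1,4-diene F6. Suzuki–Miyaura coupling of F4 with F6 (PdCl2(dppf), K3PO4, THF/H2O, rt) proceeds with retention of both alkene geometries and gives 18.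

**Further compounds**
F1 | step 2 | 3-(hydroxymethyl)-3-methylundec-10-en-2-one (racemic) | CC(=O)C(C)(CO)CCCCCCC=C
F2 | step 2 | 3-(iodomethyl)-3-methylundec-10-en-2-one (racemic) | CC(=O)C(C)(CI)CCCCCCC=C
F3 | step 5 | racemic methyl 2-[(3R*,5S*)-3,5-dimethyl-5-(oct-7-en-1-yl)-1,2-dioxolan-3-yl]acetate | C=CCCCCCC[C@@]1(C)C[C@](C)(CC(=O)OC)OO1.C=CCCCCCC[C@]1(C)C[C@@](C)(CC(=O)OC)OO1
F4 | step 9 | methyl 2-[(3R,5S)-3,5-dimethyl-5-[(7E)-8-(4,4,5,5-tetramethyl-1,3,2-dioxaborolan-2-yl)oct-7-en-1-yl]-1,2-dioxolan-3-yl]acetate | CC1(C)OB(/C=C/CCCCCC[C@@]2(C)C[C@](C)(CC(=O)OC)OO2)OC1(C)C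
F5 | step 9 | (3Z)-hex-3-enal | CC/C=C\CC=O
F6 | step 9 | (1E,4Z)-1-iodohepta-1,4-diene | CC/C=C\C/C=C/I
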